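## Retrosynthetic overview

1. Callophycoic acid H ⇐ tetracyclic chroman methyl ester: cleaving the tertiary C3–O aryl ether bond by E2 (with ester hydrolysis) releases the exocyclic alkene and the phenol.
2. Chroman ⇐ open-chain (10R,11S)-bromohydrin of a silyl-protected 5-geranylgeranyl arene: one cascade from a configurationally defined bromonium ion closes ring B (C6–C11), then ring A (C2–C7), then pyran ring C through the key C3–O bond.
3. Bromohydrin ⇐ (10S,11S)-epoxide: the absolute configuration is written into two C–O bonds by Sharpless epoxidation, then oxygen is exchanged for bromine by SN2; this also decides which of the four trisubstituted alkenes carries the bromonium.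
4. Epoxide ⇐ C12 allylic alcohol (SeO2 C–H oxidation) plus a prenyl nucleophile (C12–C13) ⇐ 5-farnesyl arene ⇐ methyl 3-bromo-4-hydroxybenzoate + (2E,6E)-farnesyl bromide.

Assumption: locants C1–C15 count the terpenoid chain from the benzylic carbon; ring A is the methylidene-bearing cyclohexane, ring B the bromocyclohexane, ring C the pyran; the two starting materials and Me2C=CHCH2MgCl are bought. The route is a proposal; nothing in it has been run.

## Route

Step 1
Reactants: 1 methyl 3-bromo-4-hydroxybenzoate; 2 (2E,6E)-farnesyl bromide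
Product: 4 methyl 3-bromo-4-hydroxy-5-[(2E,6E)-3,7,11-trimethyldodeca-2,6,10-trien-1-yl]benzoate, via sodium phenoxide 3 (not isolated)
Conditions: NaH, toluene, 0 °C; then 2, 23 °C, 24 h
Reagents that add atoms: none
Why: Ortho C-alkylation of a sodium phenoxide in a non-polar solvent (Claisen-type C-allylation): the tight ion pair sends the primary allylic bromide to the only free ortho carbon by SN2 with the E-alkenes retained, O-alkylation being the minor path.

Step 2
Reactants: 4 methyl 3-bromo-4-hydroxy-5-[(2E,6E)-3,7,11-trimethyldodeca-2,6,10-trien-1-yl]benzoate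
Product: 5 methyl 3-bromo-4-[(tert-butyldimethylsilyl)oxy]-5-[(2E,6E)-3,7,11-trimethyldodeca-2,6,10-trien-1-yl]benzoate
Conditions: TBSCl, imidazole, DMF, 23 °C
Reagents that add atoms: tert-butyldimethylsilyl chloride, CC(C)(C)[Si](C)(C)Cl
Why: Imidazole-promoted silyl ether formation; the silyl ether masks the acidic phenol in steps 3–7 and later serves as the oxygen nucleophile that ends the cascade.

Step 3
Reactants: 5 methyl 3-bromo-4-[(tert-butyldimethylsilyl)oxy]-5-[(2E,6E)-3,7,11-trimethyldodeca-2,6,10-trien-1-yl]benzoate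
Product: 6 methyl 3-bromo-4-[(tert-butyldimethylsilyl)oxy]-5-[(2E,6E,10E)-12-hydroxy-3,7,11-trimethyldodeca-2,6,10-trien-1-yl]benzoate
Conditions: SeO2 (0.3 equiv), t-BuOOH, salicylic acid (cat.), CH2Cl2, 0 → 23 °C
Reagents that add atoms: tert-butyl hydroperoxide, CC(C)(C)OO; selenium dioxide, O=[Se]=O
Why: Sharpless–Umbreit SeO2-catalysed allylic oxidation (ene reaction, then [2,3]-sigmatropic shift), selective for the E-methyl group of the terminal isopropylidene unit, which places the new C–O bond on C12 next to the C10=C11 alkene.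

Step 4
Reactants: 6 methyl 3-bromo-4-[(tert-butyldimethylsilyl)oxy]-5-[(2E,6E,10E)-12-hydroxy-3,7,11-trimethyldodeca-2,6,10-trien-1-yl]benzoate
Product: 7 methyl 3-bromo-4-[(tert-butyldimethylsilyl)oxy]-5-[(2E,6E,10S,11S)-10,11-epoxy-12-hydroxy-3,7,11-trimethyldodeca-2,6-dien-1-yl]benzoate
Conditions: Ti(OiPr)4 (10 mol %), L-(+)-diethyl tartrate (12 mol %), t-BuOOH, 4 Å sieves, CH2Cl2, −20 °C
Reagents that add atoms: tert-butyl hydroperoxide, CC(C)(C)OO
Why: Sharpless asymmetric epoxidation: the C12 hydroxyl directs the titanium–tartrate catalyst to the C10=C11 alkene only, and L-(+)-diethyl tartrate gives the (2S,3S)-type epoxy alcohol known for E-allylic alcohols, here (10S,11S), which fixes the absolute configuration of the synthesis in two C–O bonds.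

Step 5
Reactants: 7 methyl 3-bromo-4-[(tert-butyldimethylsilyl)oxy]-5-[(2E,6E,10S,11S)-10,11-epoxy-12-hydroxy-3,7,11-trimethyldodeca-2,6-dien-1-yl]benzoate
Product: 9 methyl 3-bromo-4-[(tert-butyldimethylsilyl)oxy]-5-[(2E,6E,10S,11S)-10,11-epoxy-3,7,11,15-tetramethylhexadeca-2,6,14-trien-1-yl]benzoate, via epoxy triflate 8 (not isolated)
Conditions: Tf2O, 2,6-lutidine, CH2Cl2, −78 °C; then (Me2C=CHCH2)2CuMgCl [from Me2C=CHCH2MgCl and CuBr·SMe2], THF, −78 to −40 °C
Reagents that add atoms: 3-methylbut-2-enylmagnesium chloride, CC(C)=CC[Mg]Cl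
Why: O-triflation, then copper-mediated sp3–sp3 coupling (SN2 at the primary triflate) in which the prenyl cuprate bonds through its unhindered CH2 terminus; ester, aryl bromide and epoxide are inert to the cuprate at −78 °C and the epoxide stereocentres are not touched.

Step 6
Reactants: 9 methyl 3-bromo-4-[(tert-butyldimethylsilyl)oxy]-5-[(2E,6E,10S,11S)-10,11-epoxy-3,7,11,15-tetramethylhexadeca-2,6,14-trien-1-yl]benzoate
Product: 10 methyl 3-bromo-5-[(2E,6E,10R,11S)-10-bromo-11-hydroxy-3,7,11,15-tetramethylhexadeca-2,6,14-trien-1-yl]-4-[(tert-butyldimethylsilyl)oxy]benzoate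
Conditions: Li2NiBr4, THF, 0 → 23 °C; H2O
Reagents that add atoms: dilithium tetrabromonickelate, [Li+].[Li+].Br[Ni-2](Br)(Br)Br
Why: Regioselective SN2 opening of the trisubstituted epoxide by bromide at the less substituted carbon (bromohydrin synthesis with Li2NiBr4), inverting C10 to R so that bromine lies anti to the tertiary C11–O bond, which is kept as the future leaving group.

Step 7
Reactants: 10 methyl 3-bromo-5-[(2E,6E,10R,11S)-10-bromo-11-hydroxy-3,7,11,15-tetramethylhexadeca-2,6,14-trien-1-yl]-4-[(tert-butyldimethylsilyl)oxy]benzoate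
Product: 13 tetracyclic chroman methyl ester (aryl oxygen bonded to C3; all ring fusions trans; C3–O, C10–Br, C11-homoprenyl and C2–CH2Ar equatorial; C3-, C7- and C11-methyl axial on one face; 2S,3S,6S,7R,10R,11R in chain locants), via tertiary triflate 11 (not isolated), via bromonium triflate 12 (not isolated)
Conditions: Tf2O, 2,6-di-tert-butyl-4-methylpyridine, CH2Cl2 (0.005 M), −78 → −40 °C
Reagents that add atoms: none
Why: Proposed new method: triflation of the tertiary alcohol anti to the C10–Br bond gives a triflate that ionises at −78 °C with neighbouring-bromine participation to a single enantiopure bromonium ion with a non-nucleophilic counter-ion; with no free Br+ donor present the bromonium sits only at C10/C11, the 6,7-alkene opens it at C11 with inversion (net retention of the Sharpless C11 configuration, C10 untouched) through a chair–chair array, the 2,3-alkene attacks C7, and the silyl ether oxygen captures the C3 cation anti, passing its silyl group to triflate, so C6, C7, C2 and C3 follow from all-anti additions to the E,E-diene; closest known reaction types are Br+-induced polyene cyclisation (for example with bromodiethylsulfonium bromopentachloroantimonate), generation of configurationally defined bromonium ions from enantiopure bromohydrin derivatives, and silyl ether participation in haloetherification.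

Step 8
Reactants: 13 tetracyclic chroman methyl ester
Product: 15 callophycoic acid H, 3-bromo-5-{[(1R,4aS,5R,6R,8aS)-6-bromo-5,8a-dimethyl-2-methylidene-5-(4-methylpent-3-en-1-yl)decahydronaphthalen-1-yl]methyl}-4-hydroxybenzoic acid, via potassium carboxylate 14 (not isolated)
Conditions: KOt-Bu (8 equiv), H2O (2 equiv), 18-crown-6, THF, 23 °C then 60 °C; 1 M HCl to pH 4, 0 °C
Reagents that add atoms: water, O
Why: Proposed new method: after in-flask ester hydrolysis (KOH from KOt-Bu and water), tert-butoxide effects an E2 elimination across the tertiary C3–O aryl ether bond, the 2-bromo-4-carboxylatophenoxide being a fair leaving group (phenol pKa about 8–9); because the C3–O bond is equatorial in the rigid trans-fused system only a hydrogen of the axial C3 methyl group can be anti-periplanar, so the alkene can only form exocyclic (the Hofmann preference of poor leaving groups points the same way) and no stereocentre of the target is touched; closest known reaction types are Hofmann-type E2 eliminations with KOt-Bu and the base-induced ring opening of 2,3-dihydrobenzofurans to 2-vinylphenols.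

## Compound list

1 | methyl 3-bromo-4-hydroxybenzoate | COC(=O)c1ccc(O)c(Br)c1 | starting material
2 | (2E,6E)-farnesyl bromide, (2E,6E)-1-bromo-3,7,11-trimethyldodeca-2,6,10-triene | BrC/C=C(\C)CC/C=C(\C)CCC=C(C)C | starting material
3 | sodium 2-bromo-4-(methoxycarbonyl)phenoxide | COC(=O)c1ccc([O-])c(Br)c1.[Na+] | intermediate
4 | methyl 3-bromo-4-hydroxy-5-[(2E,6E)-3,7,11-trimethyldodeca-2,6,10-trien-1-yl]benzoate | COC(=O)c1cc(Br)c(O)c(C/C=C(\C)CC/C=C(\C)CCC=C(C)C)c1 | intermediate
5 | methyl 3-bromo-4-[(tert-butyldimethylsilyl)oxy]-5-[(2E,6E)-3,7,11-trimethyldodeca-2,6,10-trien-1-yl]benzoate | COC(=O)c1cc(Br)c(O[Si](C)(C)C(C)(C)C)c(C/C=C(\C)CC/C=C(\C)CCC=C(C)C)c1 | intermediate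
6 | methyl 3-bromo-4-[(tert-butyldimethylsilyl)oxy]-5-[(2E,6E,10E)-12-hydroxy-3,7,11-trimethyldodeca-2,6,10-trien-1-yl]benzoate | COC(=O)c1cc(Br)c(O[Si](C)(C)C(C)(C)C)c(C/C=C(\C)CC/C=C(\C)CC/C=C(\C)CO)c1 | intermediate
7 | methyl 3-bromo-4-[(tert-butyldimethylsilyl)oxy]-5-[(2E,6E,10S,11S)-10,11-epoxy-12-hydroxy-3,7,11-trimethyldodeca-2,6-dien-1-yl]benzoate | COC(=O)c1cc(Br)c(O[Si](C)(C)C(C)(C)C)c(C/C=C(\C)CC/C=C(\C)CC[C@@H]2O[C@@]2(C)CO)c1 | intermediate
8 | 12-O-triflate of 7, methyl 3-bromo-4-[(tert-butyldimethylsilyl)oxy]-5-[(2E,6E,10S,11S)-10,11-epoxy-3,7,11-trimethyl-12-(trifluoromethanesulfonyloxy)dodeca-2,6-dien-1-yl]benzoate | COC(=O)c1cc(Br)c(O[Si](C)(C)C(C)(C)C)c(C/C=C(\C)CC/C=C(\C)CC[C@@H]2O[C@@]2(C)COS(=O)(=O)C(F)(F)F)c1 | intermediate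
9 | methyl 3-bromo-4-[(tert-butyldimethylsilyl)oxy]-5-[(2E,6E,10S,11S)-10,11-epoxy-3,7,11,15-tetramethylhexadeca-2,6,14-trien-1-yl]benzoate | COC(=O)c1cc(Br)c(O[Si](C)(C)C(C)(C)C)c(C/C=C(\C)CC/C=C(\C)CC[C@@H]2O[C@@]2(C)CCC=C(C)C)c1 | intermediate
10 | methyl 3-bromo-5-[(2E,6E,10R,11S)-10-bromo-11-hydroxy-3,7,11,15-tetramethylhexadeca-2,6,14-trien-1-yl]-4-[(tert-butyldimethylsilyl)oxy]benzoate | COC(=O)c1cc(Br)c(O[Si](C)(C)C(C)(C)C)c(C/C=C(\C)CC/C=C(\C)CC[C@@H](Br)[C@@](C)(O)CCC=C(C)C)c1 | intermediate
11 | 11-O-triflate of 10 (10R,11S) | COC(=O)c1cc(Br)c(O[Si](C)(C)C(C)(C)C)c(C/C=C(\C)CC/C=C(\C)CC[C@@H](Br)[C@@](C)(OS(=O)(=O)C(F)(F)F)CCC=C(C)C)c1 | intermediate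
12 | C10,C11-bridged bromonium ion of the silyl-protected (2E,6E)-polyene (10R,11R; bromine on the face opposite the former epoxide oxygen), triflate salt | COC(=O)c1cc(Br)c(O[Si](C)(C)C(C)(C)C)c(C/C=C(\C)CC/C=C(\C)CC[C@H]2[Br+][C@]2(C)CCC=C(C)C)c1.[O-]S(=O)(=O)C(F)(F)F | intermediate
13 | tetracyclic chroman methyl ester: arene, pyran ring C (O–C3), ring A, ring B, all fusions trans; 2S,3S,6S,7R,10R,11R in chain locants; equatorial C10–Br | COC(=O)c1cc(Br)c2O[C@@]3(C)CC[C@@H]4[C@@](C)(CCC=C(C)C)[C@H](Br)CC[C@@]4(C)[C@@H]3Cc2c1 | intermediate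
14 | potassium carboxylate of the chroman acid (same configuration as 13) | [K+].[O-]C(=O)c1cc(Br)c2O[C@@]3(C)CC[C@@H]4[C@@](C)(CCC=C(C)C)[C@H](Br)CC[C@@]4(C)[C@@H]3Cc2c1 | intermediate
15 | callophycoic acid H, 3-bromo-5-{[(1R,4aS,5R,6R,8aS)-6-bromo-5,8a-dimethyl-2-methylidene-5-(4-methylpent-3-en-1-yl)decahydronaphthalen-1-yl]methyl}-4-hydroxybenzoic acid | C=C1CC[C@@H]2[C@@](C)(CCC=C(C)C)[C@H](Br)CC[C@@]2(C)[C@@H]1Cc1cc(C(=O)O)cc(Br)c1O | target

## Step count and risks

Total step count: 8. Longest linear sequence: 8 steps (from 1 or 2).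

The three steps most likely to fail:

Step 5 (prenyl cuprate on the epoxy triflate). The risk is coupling through the tertiary terminus of the prenyl group, or elimination of the triflate. The fallback sets out from 7 and comes back at 9. The same triflate 8 is displaced with the symmetrical cuprate (CH2=CHCH2)2CuMgCl, which has no regiochemical ambiguity, to give the butenyl epoxide methyl 3-bromo-4-[(tert-butyldimethylsilyl)oxy]-5-[(2E,6E,10S,11S)-10,11-epoxy-3,7,11-trimethylpentadeca-2,6,14-trien-1-yl]benzoate F1. The isopropylidene terminus is then built by cross-metathesis of the vinyl group with 2-methylbut-2-ene as solvent and second-generation Grubbs catalyst (H2IMes)(PCy3)Cl2Ru=CHPh, which returns 9.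

Step 7 (new bromonium cascade). The risks are bromine transfer from the bromonium ion to another alkene of the same molecule, proton loss instead of capture by the silyl ether oxygen, and elimination of the tertiary triflate. The fallback uses known chemistry, sets out from 10 and comes back at 13. The tertiary alcohol is acylated with trifluoroacetic anhydride and pyridine to the tertiary trifluoroacetate methyl 3-bromo-5-[(2E,6E,10R,11S)-10-bromo-3,7,11,15-tetramethyl-11-(trifluoroacetoxy)hexadeca-2,6,14-trien-1-yl]-4-[(tert-butyldimethylsilyl)oxy]benzoate F2. This isolable ester is solvolysed in hexafluoroisopropanol buffered with 2,6-lutidine (0 to 40 °C). SN1 ionisation with neighbouring-bromine participation, bromohydrin esters as precursors of configurationally defined bromonium ions, and fluoroalcohol-promoted cation–olefin cyclisation are all established; the cascade closes to 13 with the silyl group passing to trifluoroacetate.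

Step 8 (new E2 opening of the chroman). The risks are a slow elimination, aryne formation at the aryl bromide, and base-induced migration of the new alkene into the ring. The fallback uses known chemistry, sets out from 13 and comes back at 15. The tertiary alkyl–oxygen bond is cleaved with Me3SiI (hexamethyldisilazane as acid scavenger, CH2Cl2, −40 °C), the established silyl iodide cleavage of tert-alkyl aryl ethers. This gives the ring-opened tertiary iodide aryl trimethylsilyl ether (C3–I, both C3 epimers, other centres as in 13) F3, whose silylated oxygen cannot re-close. Dehydroiodination with DBU and desilylation on work-up give an alkene mixture. The exocyclic isomer, callophycoic acid H methyl ester, methyl 3-bromo-5-{[(1R,4aS,5R,6R,8aS)-6-bromo-5,8a-dimethyl-2-methylidene-5-(4-methylpent-3-en-1-yl)decahydronaphthalen-1-yl]methyl}-4-hydroxybenzoate F4, is separated on AgNO3-impregnated silica and saponified with LiOH in THF/MeOH/H2O to 15. This path is less selective than the main step.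

## Further compounds

F1 | step 5 | methyl 3-bromo-4-[(tert-butyldimethylsilyl)oxy]-5-[(2E,6E,10S,11S)-10,11-epoxy-3,7,11-trimethylpentadeca-2,6,14-trien-1-yl]benzoate | COC(=O)c1cc(Br)c(O[Si](C)(C)C(C)(C)C)c(C/C=C(\C)CC/C=C(\C)CC[C@@H]2O[C@@]2(C)CCC=C)c1
F2 | step 7 | methyl 3-bromo-5-[(2E,6E,10R,11S)-10-bromo-3,7,11,15-tetramethyl-11-(trifluoroacetoxy)hexadeca-2,6,14-trien-1-yl]-4-[(tert-butyldimethylsilyl)oxy]benzoate | COC(=O)c1cc(Br)c(O[Si](C)(C)C(C)(C)C)c(C/C=C(\C)CC/C=C(\C)CC[C@@H](Br)[C@@](C)(OC(=O)C(F)(F)F)CCC=C(C)C)c1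
F3 | step 8 | ring-opened tertiary iodide aryl trimethylsilyl ether of 13 (C3–I, both C3 epimers, other centres as in 13) | CC1(I)CC[C@@H]2[C@@](C)(CCC=C(C)C)[C@H](Br)CC[C@@]2(C)[C@@H]1Cc1cc(C(=O)OC)cc(Br)c1O[Si](C)(C)C
F4 | step 8 | callophycoic acid H methyl ester, methyl 3-bromo-5-{[(1R,4aS,5R,6R,8aS)-6-bromo-5,8a-dimethyl-2-methylidene-5-(4-methylpent-3-en-1-yl)decahydronaphthalen-1-yl]methyl}-4-hydroxybenzoate | C=C1CC[C@@H]2[C@@](C)(CCC=C(C)C)[C@H](Br)CC[C@@]2(C)[C@@H]1Cc1cc(C(=O)OC)cc(Br)c1O
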